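(The constants used here belong to no real substance; the flask was simulated.)

47.5 half-lives of the balance between intermediate and target fit into the run of the flask called grey, against 0.380 of the balance between intermediate and isomer of the product. The bench rule says that a reversible step stands at balance after a few half-lives. The target balance, a pre-equilibrium, passes that rule. The isomer balance in grey does not, so the rule stops there.

- grey: starting material 0.15 M; coupling partner 0.300 M; scavenger 0.150 M; protic impurity 0.150 M; temperature 90 °C; time 1.0 min
- ochre: starting material 0.15 M; coupling partner 0.300 M; scavenger 0.150 M; protic impurity 0.150 M; temperature 115 °C; time 1.0 min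

- the flask with the highest amount of target, in percent of the starting material charged ("all alike" if they lie within 1.5 percentage points) (grey / ochre / all alike)
- final target, as a percentage of the starting material charged, in grey
- final target, as a percentage of the starting material charged, in ochre

- what is said of released group includes idle adduct
- at 90 °C the constants are as listed, elsewhere as the activation energies and enthalpies make them

    coupling partner + released group ⇌ idle adduct, settled at all times (K1 = 3.14 L mol⁻¹, ΔH1 = −34.0 kJ mol⁻¹)
    intermediate ⇌ isomer of the product (K2 = 2.57, k2 = 0.00316 s⁻¹, Ea2 = 111 kJ mol⁻¹, ΔH2 = −20.0 kJ mol⁻¹)
    starting material + protic impurity → quenched substrate (k3 = 3.14 L mol⁻¹ s⁻¹, Ea3 = 60.0 kJ mol⁻¹)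
    scavenger + released group → scavenged by-product (k4 = 4.54 L mol⁻¹ s⁻¹, Ea4 = 47.0 kJ mol⁻¹)
    intermediate ⇌ target (K5 = 1.24, k5 = 0.304 s⁻¹, Ea5 = 79.0 kJ mol⁻¹, ΔH5 = −44.0 kJ mol⁻¹)
    starting material + coupling partner → intermediate + released group (k6 = 1.73 L mol⁻¹ s⁻¹, Ea6 = 54.0 kJ mol⁻¹)
    (constants at 90 °C)

Starting material either couples with coupling partner to give intermediate or is quenched by protic impurity. At grey's charges its half-life, reckoned at the start rates, is 0.700 s, much shorter than the run. Start rates give a coupled share of 52.4% in grey.

At the early end, the bench rule gives the target a fraction f = K/(1 + K) of the target–intermediate pair. In grey, f is 55.4%.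

The late end is the limit in which the isomer balance stands too. The isomer then holds a fraction q of pair and isomer together, with q = 53.4% in grey.

Between the ends, the pair relaxes towards the isomer at a rate λ. The isomer is fed from the intermediate part of the pair, so, with k and K now the constants of the isomer step:

λ = k(1 − f) + k/K = 0.00264 s⁻¹ in grey

Joining the two ends:

keep = f × (1 − q × (1 − exp(−λt)))

In grey this is 51.0%. That number is the keep: target standing at the end per unit of starting material that coupled. The formula holds no concentration, so at fixed temperature and time it gives the same keep for other charges.

Ochre is hotter. The speed-up of 5.4 in the intermediate-to-target step measures the temperature gap, and each other constant scales as that factor raised to its own energy over that step's activation energy. The target balance constant falls to 0.485, so f is 32.7%. The isomer step gives k = 0.0337 s⁻¹ and K = 1.68. Then q is 53.0% and λ is 0.0428 s⁻¹. The run in ochre spans 3.71 half-lives of the drain, the few that the bench rule asks for. The keep in ochre is 16.7%, and the coupled share from start rates is 49.2%.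

This reckoning therefore gives:

grey: 52.4% × 51.0% = 26.7%

ochre: 49.2% × 16.7% = 8.22%

The forecast, made separately, names grey, with 26.5% in grey and 8.5% in ochre, close to these figures but not the same. Its grounds for ochre are that "the isomer drain nearly reaches equilibrium within the minute".

The simulation gives 27.8% in grey and 8.76% in ochre, so grey holds the most target and the forecast stands. At 1.00 min, quenched substrate stands at 45.5% of the charge in grey and 47.6% in ochre, while the keep of grey is 3.05 times that of ochre. Applied to the material not quenched, the keep gives 27.8% in grey and 8.75% in ochre.

A neighbour flask is like grey but holds 0.18 M of coupling partner, so the formula's keep stays 51.0%, and with its start-rate share this gives 20.3% target. The simulation gives 22.1%, and the keep applied to the material not quenched there, 56.9% being quenched, gives 22.0%.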